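**Strategy.** The target is disconnected between ring carbon C9 and side-chain methylene C11 (terpenoid numbering; ring B = C5–C10). The key step exploits the tetrasubstituted C8=C9 olefin of ring B: C9 lies between quaternary C10 and methyl-bearing C8, so a C9 ketone can enolize only towards C8 and its enol triflate fixes the olefin. In one operation the terminal vinyl group (C11=C12) of a stereodefined, silyl-protected 3-(hydroxymethyl)penta-2,4-dien-1-ol is hydroborated and the primary alkylborane is cross-coupled with this hindered triflate (B-alkyl Suzuki–Miyaura), uniting a sclareolide-derived bicycle with the C11–C15 chain. The butenolide is then attached by vinylogous aldol–elimination.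

Key step: step 7

Remark: numbering is C1–C10 for the decalin (ring A = C1–C5/C10), C11–C12 the tether, C13 the CH2OH-bearing olefin carbon, C14 and C15 the diene CH carbons, C16–C19 the butenolide; C5 and C10 come unchanged from (+)-sclareolide; ketone 6 is used as its C8-epimer mixture because C8 becomes sp2 in step 4; silyl ether 8 is taken as purchasable.

**Step 1**
Reactants: 1 (+)-sclareolide
Product: 3 9(11)-dehydrosclareolide, via 11-(phenylselanyl)sclareolide 2 (not isolated)
Conditions: LiN(i-Pr)2, THF, −78 °C; PhSeBr; then H2O2 (30% aq), pyridine, CH2Cl2, 0 °C → rt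
Reagents that add atoms: none
Why: Reich α-selenenylation of the lactone enolate should place PhSe on C11 from the less hindered α face (cis to H-9), and selenoxide syn-elimination can only use H-9, giving the C9=C11 butenolide while C5, C8 and C10 are untouched.

**Step 2**
Reactants: 3 9(11)-dehydrosclareolide
Product: 5 (2R,4aS,8aS)-2-hydroxy-2,5,5,8a-tetramethyloctahydronaphthalen-1(2H)-one, via glyoxylate ester 4 (not isolated)
Conditions: O3, CH2Cl2, −78 °C; Me2S, → rt; then K2CO3, MeOH, 0 °C
Reagents that add atoms: ozone [O-][O+]=O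
Why: Ozonolysis (Criegee cleavage) of the C9=C11 olefin turns C9 into the ketone and leaves C11–C12 as a glyoxylate on the C8 oxygen, an activated α-oxo ester that is transesterified by K2CO3/MeOH without breaking the C8–O bond, so the C8 configuration is retained.

**Step 3**
Reactants: 5 (2R,4aS,8aS)-2-hydroxy-2,5,5,8a-tetramethyloctahydronaphthalen-1(2H)-one
Product: 6 (4aS,8aS)-2,5,5,8a-tetramethyloctahydronaphthalen-1(2H)-one
Conditions: SmI2, THF/MeOH, −78 °C → rt
Reagents that add atoms: none
Why: SmI2 α-deoxygenation of an α-hydroxy ketone: the ketyl formed at C9 by divalent samarium expels hydroxide from C8 and the enolate is protonated by MeOH, giving C8 as an epimer mixture that is irrelevant because C8 becomes sp2 in step 4.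

**Step 4**
Reactants: 6 (4aS,8aS)-2,5,5,8a-tetramethyloctahydronaphthalen-1(2H)-one
Product: 7 (4aS,8aS)-2,5,5,8a-tetramethyl-3,4,4a,5,6,7,8,8a-octahydronaphthalen-1-yl trifluoromethanesulfonate
Conditions: KN(SiMe3)2, THF, −78 → 0 °C; PhNTf2, −78 °C → rt
Reagents that add atoms: N-phenylbis(trifluoromethanesulfonimide) O=S(=O)(N(c1ccccc1)S(=O)(=O)C(F)(F)F)C(F)(F)F
Why: Enolate O-sulfonylation: C10 is quaternary, so deprotonation can occur only at C8 and a single tetrasubstituted enol triflate with the C8=C9 double bond should result, as for 2,2,6-trimethylcyclohexanone.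

**Step 5**
Reactants: 8 4-{[tert-butyl(dimethyl)silyl]oxy}but-2-yn-1-ol
Product: 10 (2Z)-4-{[tert-butyl(dimethyl)silyl]oxy}-3-iodobut-2-en-1-ol, via cyclic vinylalanate 9 (not isolated)
Conditions: NaAlH2(OCH2CH2OMe)2, THF, 0 °C; then I2, −78 → 0 °C
Reagents that add atoms: iodine II
Why: Hydroxyl-directed trans-hydroalumination of the propargylic alcohol delivers hydride to C14 and aluminium to C13 within five-membered alanate 9, and iodinolysis with retention gives the Z iodide (iodine cis to C15), the low temperature suppressing β-elimination of the silyloxy group.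

**Step 6**
Reactants: 10 (2Z)-4-{[tert-butyl(dimethyl)silyl]oxy}-3-iodobut-2-en-1-ol
Product: 11 (2E)-3-({[tert-butyl(dimethyl)silyl]oxy}methyl)penta-2,4-dien-1-ol
Conditions: tributyl(vinyl)stannane, Pd2(dba)3 (cat.), AsPh3, NMP, rt → 40 °C
Reagents that add atoms: tributyl(vinyl)stannane C=C[Sn](CCCC)(CCCC)CCCC
Why: Stille coupling with retention of olefin geometry installs the C11=C12 vinyl group cis to C15, which fixes the C13=C14 configuration of the target; the free alcohol is tolerated.

**Step 7**
Reactants: 7 (4aS,8aS)-2,5,5,8a-tetramethyl-3,4,4a,5,6,7,8,8a-octahydronaphthalen-1-yl trifluoromethanesulfonate; 11 (2E)-3-({[tert-butyl(dimethyl)silyl]oxy}methyl)penta-2,4-dien-1-ol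
Product: 13 (2E)-3-({[tert-butyl(dimethyl)silyl]oxy}methyl)-5-[(4aS,8aS)-2,5,5,8a-tetramethyl-3,4,4a,5,6,7,8,8a-octahydronaphthalen-1-yl]pent-2-en-1-ol, via B-alkyl-9-BBN 12 (not isolated)
Conditions: 11, 9-BBN (2.2 equiv), THF, 0 °C → rt; then 7, Pd(dppf)Cl2 (cat.), AsPh3, Cs2CO3, DMF/H2O, 50 °C
Reagents that add atoms: none
Why: 9-BBN first converts the C15 hydroxyl into its borinate and then adds anti-Markovnikov to the only monosubstituted olefin, C11=C12, giving primary alkylborane 12; zerovalent palladium inserts into the C9–OTf bond of 7, the base-activated borate transfers C11 to palladium, and reductive elimination forms the C9(sp2)–C11(sp3) bond. The closest known reaction type is the B-alkyl Suzuki–Miyaura coupling of hindered cycloalkenyl triflates such as 2,6,6-trimethylcyclohexenyl triflate. No ring is closed and no stereocentre is created; C5 and C10 are spectators and the C13=C14 geometry set in steps 5 and 6 is carried through unchanged. The selectivities needed are chemoselective hydroboration, secured by the steric demand of 9-BBN, which leaves the trisubstituted C13=C14 olefin alone, and reductive elimination faster than β-hydride elimination, secured by the wide bite angle of dppf and by AsPh3/Cs2CO3 acceleration of transmetalation. The ring olefin cannot drift because the enol triflate already carries the C8=C9 double bond.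

**Step 8**
Reactants: 13 (2E)-3-({[tert-butyl(dimethyl)silyl]oxy}methyl)-5-[(4aS,8aS)-2,5,5,8a-tetramethyl-3,4,4a,5,6,7,8,8a-octahydronaphthalen-1-yl]pent-2-en-1-ol
Product: 14 (2E)-3-({[tert-butyl(dimethyl)silyl]oxy}methyl)-5-[(4aS,8aS)-2,5,5,8a-tetramethyl-3,4,4a,5,6,7,8,8a-octahydronaphthalen-1-yl]pent-2-enal
Conditions: MnO2, CH2Cl2, rt
Reagents that add atoms: none
Why: Allylic oxidation with MnO2 is selective for the primary allylic alcohol and, being neutral and heterogeneous, should leave the silyl ether, the tetrasubstituted ring olefin and the C13=C14 geometry untouched.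

**Step 9**
Reactants: 14 (2E)-3-({[tert-butyl(dimethyl)silyl]oxy}methyl)-5-[(4aS,8aS)-2,5,5,8a-tetramethyl-3,4,4a,5,6,7,8,8a-octahydronaphthalen-1-yl]pent-2-enal; 15 4-methylfuran-2(5H)-one
Product: 18 O-silyl-protected target, via silyloxyfuran 16 (not isolated), via silyl aldol adduct 17 (not isolated)
Conditions: 15, t-BuMe2SiOTf, i-Pr2NEt, CH2Cl2, 0 °C; then 14, −78 °C → rt; then DBU, rt
Reagents that add atoms: none
Why: One-pot vinylogous Mukaiyama aldol/elimination: silyloxyfuran 16 attacks the silyl triflate-activated aldehyde through its C5 position (future C16) in 1,2-fashion, and DBU removes the acidic C16 proton of 17 to expel silanolate (E1cB), which is stereoconvergent and should give the Z ylidene because the dienyl chain avoids the C17 methyl group.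

**Step 10**
Reactants: 18 O-silyl-protected target
Product: 19 target
Conditions: HF·pyridine, pyridine, THF, 0 °C → rt
Reagents that add atoms: none
Why: Fluoride cleavage of the primary silyl ether under buffered, weakly acidic conditions should spare the base-sensitive ylidene butenolide and both diene geometries.

**Compound list**

1 | (+)-sclareolide, (3aR,5aS,9aS,9bR)-3a,6,6,9a-tetramethyldecahydronaphtho[2,1-b]furan-2(1H)-one | O=C1C[C@H]2[C@@](C)(CC[C@H]3C(C)(C)CCC[C@]23C)O1 | starting material
2 | 11-(phenylselanyl)sclareolide (PhSe on the carbon α to the lactone carbonyl, expected α, cis to H-9; C11 left undefined) | O=C1C([Se]c2ccccc2)[C@H]3[C@@](C)(CC[C@H]4C(C)(C)CCC[C@]34C)O1 | intermediate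
3 | 9(11)-dehydrosclareolide, (3aR,5aS,9aS)-3a,6,6,9a-tetramethyl-4,5,5a,6,7,8,9,9a-octahydronaphtho[2,1-b]furan-2(3aH)-one | O=C1C=C2[C@@](C)(CC[C@H]3C(C)(C)CCC[C@]23C)O1 | intermediate
4 | (2R,4aS,8aS)-2,5,5,8a-tetramethyl-1-oxodecahydronaphthalen-2-yl oxoacetate (glyoxylate ester) | O=C1[C@](C)(OC(=O)C=O)CC[C@H]2C(C)(C)CCC[C@]12C | intermediate
5 | (2R,4aS,8aS)-2-hydroxy-2,5,5,8a-tetramethyloctahydronaphthalen-1(2H)-one | O=C1[C@](C)(O)CC[C@H]2C(C)(C)CCC[C@]12C | intermediate
6 | (4aS,8aS)-2,5,5,8a-tetramethyloctahydronaphthalen-1(2H)-one (C2 epimer mixture, C2 left undefined) | O=C1C(C)CC[C@H]2C(C)(C)CCC[C@]12C | intermediate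
7 | (4aS,8aS)-2,5,5,8a-tetramethyl-3,4,4a,5,6,7,8,8a-octahydronaphthalen-1-yl trifluoromethanesulfonate | FC(F)(F)S(=O)(=O)OC1=C(C)CC[C@H]2C(C)(C)CCC[C@]12C | intermediate
8 | 4-{[tert-butyl(dimethyl)silyl]oxy}but-2-yn-1-ol | OCC#CCO[Si](C)(C)C(C)(C)C | starting material
9 | sodium 3-({[tert-butyl(dimethyl)silyl]oxy}methyl)-2,2-bis(2-methoxyethoxy)-2,5-dihydro-1,2-oxaluminol-2-uide (cyclic vinylalanate) | [Na+].COCCO[Al-]1(OCCOC)OCC=C1CO[Si](C)(C)C(C)(C)C | intermediate
10 | (2Z)-4-{[tert-butyl(dimethyl)silyl]oxy}-3-iodobut-2-en-1-ol | OC/C=C(\I)CO[Si](C)(C)C(C)(C)C | intermediate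
11 | (2E)-3-({[tert-butyl(dimethyl)silyl]oxy}methyl)penta-2,4-dien-1-ol | OC/C=C(\C=C)CO[Si](C)(C)C(C)(C)C | intermediate
12 | 9-[(3E)-5-(9-borabicyclo[3.3.1]nonan-9-yloxy)-3-({[tert-butyl(dimethyl)silyl]oxy}methyl)pent-3-en-1-yl]-9-borabicyclo[3.3.1]nonane | B1(OC/C=C(\CCB2C3CCCC2CCC3)CO[Si](C)(C)C(C)(C)C)C2CCCC1CCC2 | intermediate
13 | (2E)-3-({[tert-butyl(dimethyl)silyl]oxy}methyl)-5-[(4aS,8aS)-2,5,5,8a-tetramethyl-3,4,4a,5,6,7,8,8a-octahydronaphthalen-1-yl]pent-2-en-1-ol | OC/C=C(\CCC1=C(C)CC[C@H]2C(C)(C)CCC[C@]12C)CO[Si](C)(C)C(C)(C)C | intermediate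
14 | (2E)-3-({[tert-butyl(dimethyl)silyl]oxy}methyl)-5-[(4aS,8aS)-2,5,5,8a-tetramethyl-3,4,4a,5,6,7,8,8a-octahydronaphthalen-1-yl]pent-2-enal | O=C/C=C(\CCC1=C(C)CC[C@H]2C(C)(C)CCC[C@]12C)CO[Si](C)(C)C(C)(C)C | intermediate
15 | 4-methylfuran-2(5H)-one | CC1=CC(=O)OC1 | starting material
16 | tert-butyl(dimethyl)[(4-methylfuran-2-yl)oxy]silane | Cc1coc(O[Si](C)(C)C(C)(C)C)c1 | intermediate
17 | 5-[(2E)-1-{[tert-butyl(dimethyl)silyl]oxy}-3-({[tert-butyl(dimethyl)silyl]oxy}methyl)-5-[(4aS,8aS)-2,5,5,8a-tetramethyl-3,4,4a,5,6,7,8,8a-octahydronaphthalen-1-yl]pent-2-en-1-yl]-4-methylfuran-2(5H)-one (diastereomer mixture at the two new centres) | CC1=CC(=O)OC1C(O[Si](C)(C)C(C)(C)C)/C=C(\CCC2=C(C)CC[C@H]3C(C)(C)CCC[C@]23C)CO[Si](C)(C)C(C)(C)C | intermediate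
18 | (5Z)-5-{(2E)-3-({[tert-butyl(dimethyl)silyl]oxy}methyl)-5-[(4aS,8aS)-2,5,5,8a-tetramethyl-3,4,4a,5,6,7,8,8a-octahydronaphthalen-1-yl]pent-2-en-1-ylidene}-4-methylfuran-2(5H)-one | CC1=CC(=O)O/C1=C\C=C(\CO[Si](C)(C)C(C)(C)C)CCC1=C(C)CC[C@H]2C(C)(C)CCC[C@]12C | intermediate
19 | (5Z)-5-{(2E)-3-(hydroxymethyl)-5-[(4aS,8aS)-2,5,5,8a-tetramethyl-3,4,4a,5,6,7,8,8a-octahydronaphthalen-1-yl]pent-2-en-1-ylidene}-4-methylfuran-2(5H)-one | CC1=CC(=O)O/C1=C\C=C(\CO)CCC1=C(C)CC[C@H]2C(C)(C)CCC[C@]12C | target

**Totals and risks**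

Total step count: 10. Longest linear sequence: 8 (steps 1–4 and 7–10); steps 5 and 6 form the two-step side branch.

Steps most likely to fail:

1. Step 7. The palladium centre at C9, flanked by quaternary C10 and the C8 methyl group, may undergo transmetalation too slowly, so that protodeboronation or β-hydride elimination of the alkyl group outruns coupling. The fallback is a polarity-inverted, nickel-catalysed reductive union that sets out from dienol 11 and triflate 7. Borane 12 is formed as in step 7 and iodinated in the same flask (I2, NaOMe, MeOH, 0 °C) to (2E)-3-({[tert-butyl(dimethyl)silyl]oxy}methyl)-5-iodopent-2-en-1-ol F1. Cross-electrophile coupling of this iodide with 7 (NiBr2(dme), 4,4′-di-tert-butyl-2,2′-bipyridine, Zn powder, NaI, DMA, rt) should form the same C9–C11 bond by capture of the primary alkyl radical at an alkenylnickel species, and the sequence comes back to the route at alcohol 13.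

2. Step 3. Cleavage of the hindered tertiary C8–O bond may stay incomplete, or the C9 carbonyl may be reduced further. The fallback sets out from ketol 5, which is dehydrated (SOCl2, pyridine, CH2Cl2, 0 °C) to a mixture of the endocyclic enone (4aS,8aS)-2,5,5,8a-tetramethyl-4a,5,6,7,8,8a-hexahydronaphthalen-1(4H)-one F2 and the exocyclic enone (4aS,8aS)-5,5,8a-trimethyl-2-methylideneoctahydronaphthalen-1(2H)-one F3. Conjugate reduction of the mixture with LiBH(s-Bu)3 (THF, −78 °C) funnels both isomers into the same C8=C9 enolate, which is trapped in the same flask with PhNTf2. This comes back to the route at triflate 7 and bypasses ketone 6.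

3. Step 9. The silyl triflate may ionize the doubly allylic silyloxy group of 17, eroding the C13=C14 geometry, or the elimination may stay incomplete or unselective. The fallback sets out from enal 14, which is homologated with LiC(N2)SiMe3 (THF, −78 °C → rt, Colvin rearrangement) to the enyne tert-butyl(dimethyl){[(2E)-2-{2-[(4aS,8aS)-2,5,5,8a-tetramethyl-3,4,4a,5,6,7,8,8a-octahydronaphthalen-1-yl]ethyl}pent-2-en-4-yn-1-yl]oxy}silane F4. Tandem Sonogashira coupling and 5-exo-dig lactonization of this enyne with (2Z)-3-iodobut-2-enoic acid F5 (made from but-2-ynoic acid with NaI in AcOH), using Pd(PPh3)4, CuI and Et3N in MeCN at rt, should build the Z ylidene butenolide under neutral to basic conditions and comes back to the route at silyl ether 18.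

**Further compounds**

F1 | step 7 | (2E)-3-({[tert-butyl(dimethyl)silyl]oxy}methyl)-5-iodopent-2-en-1-ol | OC/C=C(\CCI)CO[Si](C)(C)C(C)(C)C
F2 | step 3 | (4aS,8aS)-2,5,5,8a-tetramethyl-4a,5,6,7,8,8a-hexahydronaphthalen-1(4H)-one | O=C1C(C)=CC[C@H]2C(C)(C)CCC[C@]12C
F3 | step 3 | (4aS,8aS)-5,5,8a-trimethyl-2-methylideneoctahydronaphthalen-1(2H)-one | O=C1C(=C)CC[C@H]2C(C)(C)CCC[C@]12C
F4 | step 9 | tert-butyl(dimethyl){[(2E)-2-{2-[(4aS,8aS)-2,5,5,8a-tetramethyl-3,4,4a,5,6,7,8,8a-octahydronaphthalen-1-yl]ethyl}pent-2-en-4-yn-1-yl]oxy}silane | C#C/C=C(\CCC1=C(C)CC[C@H]2C(C)(C)CCC[C@]12C)CO[Si](C)(C)C(C)(C)C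
F5 | step 9 | (2Z)-3-iodobut-2-enoic acid | C/C(I)=C/C(O)=O
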